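47.8 % of G in Saturday's run against 40.5 % in Sunday's, both read at 6.00 min with Q charged alike at 1.5 M: I begin from that gap.

| flask | Q | D | remark | time |
|---|---|---|---|---|
| Sunday's | 1.5 M | 1.5 M | run made earlier |  |
| Saturday's | 1.5 M | 2.3 M | run made earlier |  |
| Friday's | 0.75 M | 1.05 M | run made earlier |  |
| flask | 1.5 M | 1.05 M |  | 10 min |

| run | time / min | Q / % | G / % | E / % |
|---|---|---|---|---|
| Sunday's | 0.500 | 32.0 | 34.2 | 23.5 |
| Sunday's | 0.833 | 19.3 | 37.6 | 28.4 |
| Sunday's | 1.33 | 9.9 | 38.3 | 31.5 |
| Sunday's | 2.00 | 4.5 | 39.6 | 33.8 |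
| Sunday's | 4.00 | 2.6 | 39.7 | 35.1 |
| Sunday's | 6.00 | 2.9 | 40.5 | 35.0 |
| Saturday's | 0.417 | 32.1 | 41.0 | 19.6 |
| Saturday's | 1.33 | 8.4 | 46.9 | 28.0 |
| Saturday's | 2.00 | 3.8 | 47.3 | 30.0 |
| Saturday's | 3.00 | 1.8 | 47.2 | 30.6 |
| Saturday's | 5.00 | 2.1 | 48.0 | 30.0 |
| Saturday's | 6.00 | 1.7 | 47.8 | 30.1 |
| Friday's | 1.33 | 9.9 | 36.6 | 32.8 |
| Friday's | 2.50 | 3.5 | 37.9 | 35.4 |
| Friday's | 4.00 | 2.2 | 38.2 | 35.7 |
| Friday's | 5.00 | 2.2 | 38.6 | 35.3 |
| Friday's | 6.00 | 1.7 | 38.9 | 36.0 |

(standard deviation of a reading: 0.3 percentage points)

- the reaction counts as stopped when no species that holds the Q changes by six tenths of a point or more over the second half of the time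

* which holds at 10 min: what has brought the reaction to rest, or that it has not come to rest (it is still moving / all of Q has reacted / forward and back rates have come level)
* conversion of Q at 10 min
* amount of G at 10 min, in percent of the Q charged
* amount of E at 10 min, in percent of the Q charged
* amount of G if the flask were left three thousand times as long, in percent of the Q charged

*Which concentration do you follow?* D. Between those two runs the charge of D moves from 1.5 M to 2.3 M and the charge of Q stays put, so the gap in G belongs to D.

*How do you measure G?* By its odds, w: G divided by what is not G, both as fractions of the Q charged. Sunday's last Q, G and E fall 22 percentage points short of the charge, so "not G" must count the unseen part too. Sunday's w is 0.681 and Saturday's is 0.916.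

*What do you carry forward?* The apparent reaction order of the odds in D, n = 0.694: the logarithm of the ratio of the odds over the logarithm of the ratio of the D charges, with Q held at 1.5 M.

*And this flask?* It has Sunday's Q and 1.05 M of D. Scaling Sunday's w by the ratio of the D charges raised to n gives w = 0.531. Since G is w over one plus w, my reckoning is G = 34.7 %.

*Why not start from Friday's run, which has that D?* It has half the Q, and its odds at 6.00 min read 0.637, higher than my 0.531, so by this reckoning Q moves w too.

*The weak spot?* 1.05 M lies below both charges that gave n, so n is carried beyond its two points, and both odds were read at 6.00 min, not at 10 min.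

The forecast, made from the same runs, gives: forward and back rates have come level; conversion 97.6 %; G 33.5 %; E 38.7 %; G after the long wait 38 %. On D it says: “D therefore seems to be destroyed”. Its G is lower than mine, and it comes from its own scaling.

The flask gives: forward and back rates have come level; conversion 97.5 %; G 34.0 %; E 38.5 %; G after the long wait 34.6 %. The forecast stands within its margins.

    2 D → J (k = 0.0340 M⁻¹ s⁻¹)
    E ⇌ L (K = 0.650, k = 0.0440 s⁻¹)
    Q ⇌ E (K = 15.0, k = 0.0210 s⁻¹)
    Q + D → G (k = 0.0330 M⁻¹ s⁻¹)

The flask's odds come to 0.515, against the 0.531 reckoned from n. Now take a neighbour, like this flask but charged with 2.6 M of D, which lies above the charges that gave n. Scaling Sunday's w in the same way gives w = 0.997, so G = 49.9 %. At 10 min that neighbour holds 50.7 % of G.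

All runs come from a simulation from invented constants, and the scatter is random.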